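**The question.** Which of oak and ash ends with the larger excess of right-handed substrate, and what would have to be true for ash not to be that flask?

in all of them: left-handed substrate 0.28 M; right-handed substrate 0.28 M; free catalyst 2 mol%

| charge | coupling partner | remark | time |
|---|---|---|---|
| Tuesday's | 0.50 equiv | run made earlier |  |
| Sunday's | 1.3 equiv | run made earlier |  |
| Thursday's | 2.1 equiv | run made earlier |  |
| oak | 0.600 equiv |  | 2.0 h |
| ash | 2.40 equiv |  | 2.0 h |

| run | time / min | right-handed substrate / % | left-handed substrate / % | left-handed product / % |
|---|---|---|---|---|
| Tuesday's | 5.00 | 49 | 47 | 4 |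
| Tuesday's | 10.0 | 46 | 45 | 6 |
| Tuesday's | 15.0 | 44 | 44 | 7 |
| Tuesday's | 30.0 | 44 | 42 | 8 |
| Tuesday's | 60.0 | 46 | 40 | 9 |
| Sunday's | 5.00 | 43 | 41 | 6 |
| Sunday's | 10.0 | 42 | 36 | 11 |
| Sunday's | 15.0 | 38 | 35 | 13 |
| Sunday's | 30.0 | 40 | 33 | 19 |
| Sunday's | 60.0 | 36 | 31 | 21 |
| Thursday's | 5.00 | 45 | 36 | 10 |
| Thursday's | 15.0 | 39 | 32 | 20 |
| Thursday's | 30.0 | 36 | 27 | 20 |
| Thursday's | 40.0 | 33 | 28 | 22 |
| Thursday's | 60.0 | 34 | 25 | 23 |

(readings scatter by 1.5 percentage points)

- free catalyst is single-handed; left-handed substrate and right-handed substrate are mirror images of each other, charged as a racemate, each of them at the stated concentration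
- an excess is below zero if the other one leads

- which one finishes higher in excess of right-handed substrate over left-handed substrate among what is left of the two ("neither" within 2 percentage points) (oak / ash / neither)
- excess of right-handed substrate over left-handed substrate among what is left of the two at the end, oak
- excess of right-handed substrate over left-handed substrate among what is left of the two at the end, ash

**Fraction left.** The mirror images share one catalyst and one partner, so I take the ratio of the logarithms of their fractions left as a constant, the selectivity factor s. Thursday's readings from 30.0 min on, averaged, give s = 1.67. With m the fraction of both substrates left, ([left-handed substrate] + [right-handed substrate]) over its charged value, the excess at moderate conversion is g·ln(1/m), where g is the excess slope, s minus one over s plus one, 0.252.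

**Turned round.** If one partner makes one product, oak's 0.600 equiv, counted on the left-handed substrate, holds its m at or above 70.0%, so my reckoned excess for oak stays at or under 8.97%. For ash not to lead, its reckoned excess must finish no higher than 2 percentage points above that ceiling. Yet Thursday's flask, with less partner than ash, reckons to 13.3% at its last reading, 4.3 points above the ceiling. By this slope, ash would have to end with less substrate consumed than Thursday's flask shows at that reading.

**My reckoning.** Running ln(1/m) from the last readings straight along the partner charge, I get 4.58% for oak and 14.5% for ash.

**The forecast.** It names ash, with 7% for oak and 19% for ash, both above mine, noting that “The plateau rises with partner loading”.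

**The result.** The flask gives ash: 5.28% for oak and 14.5% for ash.

    coupling partner → decomposed reagent (k = 1.15 × 10⁻⁴ /s)
    coupling partner + free catalyst + left-handed substrate → free catalyst + left-handed product (k = 0.493 /M²/s)
    coupling partner + free catalyst + right-handed substrate → free catalyst + right-handed product (k = 0.303 /M²/s)
    coupling partner + free catalyst → spent catalyst (k = 0.00337 /M/s)
    coupling partner ⇌ dormant form (K = 4.58, k = 7.68 × 10⁻⁴ /s)

**Its use.** At 2.00 h ash has 7.23% of its free catalyst left and 63% of its charged right-handed substrate still there, unbound. The slope g on ash's m gives 15.2%. On the neighbour of ash with 3.4 mol% of free catalyst it gives 24.1%, where that flask stands at 23.1%.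

The data are calculated with made-up constants; scatter was added.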